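The earlier runs and the new flask stem from a simulated flask for an exercise, and the scatter is random.

At 90.0 s, the last reading of the flask, I read its table column by column.

| setting | south-west | flask |
|---|---|---|
| left-handed substrate | 10 mM | 10 mM |
| right-handed substrate | 10 mM | 10 mM |
| reagent | 15 mM | 15.0 mM |
| catalyst | 0.50 mM | 0.50 mM |
| remark | the very flask that is asked about, followed so far |  |
| time |  | 4.0 min |

- south-west (time / s: left-handed substrate / %, right-handed substrate / %, left-handed product / %): 10.0: 37, 48, 15; 12.0: 40, 47, 10; 20.0: 30, 49, 19; 25.0: 29, 50, 19; 40.0: 27, 50, 23; 60.0: 20, 47, 24; 90.0: 15, 51, 35

(scatter of a reading: 2 percentage points)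

- catalyst is single-handed; left-handed substrate and right-handed substrate are mirror images of each other, charged as a racemate, each of them at the stated concentration
- the analysis behind the earlier runs scatters by 2 percentage points, standard deviation
- an excess is the difference of the two amounts in percent of their sum
- an excess is below zero if the other one leads

1. part of the left-handed substrate and right-handed substrate charged together that has reacted at 4.0 min
2. excess of left-handed product over right-handed product in the product at 4.0 min
3. excess of right-handed substrate over left-handed substrate among what is left of the two at 4.0 min

The right-handed column stays between 47% and 51%, with a scatter of 2 percentage points, so that substrate barely moves. The left-handed column falls to 15% as its product reaches 35%, and in the last row the two sum to 50.0%. Reading down, the fall slows: the left-handed column is at 30% by 20.0 s, and the next 70.0 s take 15 points.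

So I ask for the end state. The reagent is not read, and I assume one reagent per product. The quantity to carry is then the reagent surplus s, the reagent charged less the left-handed substrate charged: 5.00 mM. Since s is positive, left-handed substrate is the limiting reagent of the left-handed conversion. While the right-handed substrate barely moves, reagent left is about s plus left-handed substrate left, which is near 8.00 mM at the last reading. Holding the right-handed substrate still, I commit to c below 50.0% at 4.0 min, with reagent above s.

The forecast gives c 44.5% (38% to 49%), eP 93% (82% to 100%) and eS 75% (60% to 90%). Of the slowing it says: “This suggests slowing from product inhibition, reagent depletion or partial catalyst decay.” By my balance, its c leaves 6.10 mM of reagent.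

The flask gives c 43.3%, eP 96.8% and eS 73.9%, each inside the forecast's range.

    reagent + catalyst + right-handed substrate → catalyst + right-handed product (k = 34.0 M⁻² s⁻¹)
    catalyst ⇌ dormant form (K = 2.00, k = 0.0300 s⁻¹)
    reagent → decomposition product (k = 4.50 × 10⁻⁵ s⁻¹)
    reagent + catalyst + left-handed substrate → catalyst + left-handed product (k = 4600 M⁻² s⁻¹)

At 4.00 min this kinetic resolution stands at c 43.3%, short of 50.0%. There s plus the 7.39% of left-handed substrate gives 6.48 mM of reagent, and the flask holds 6.25 mM, with 0.702% of right-handed product and 0.0887 mM of decomposition product also formed. By 0.400 min the catalyst is down to 56.0% of its charge, with 44.0% dormant form, while the left-handed conversion has brought its substrate to 29.8%. From 2.00 min that conversion runs on with catalyst near 33.6%; at 0.446 min it uses reagent 78 times as fast as the right-handed one.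

In a neighbour flask, the same but with 6.0 mM of reagent, s is −4.00 mM, so reagent limits that neighbour: at one reagent per product, c has a ceiling of 30.0%, and left-handed substrate a floor of 20.0%. That neighbour gives c 23.4%, with left-handed substrate at 26.9% and reagent at 21.7% of its charge.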